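**Strategy.** The dihydropyran ring is built by a formal [3+3] anionic annulation. O1–C2–C3 of the chroman is the three-atom unit of an enantiopure aryl oxirane, so C2 is set beforehand by hydrolytic kinetic resolution. C4–C4a–C8a comes from 4-(benzyloxy)-2-fluorobenzaldehyde as its 1,3-dithiane: C4 is a masked acyl anion and C8a carries fluorine. In one pot the lithiated dithiane opens the oxirane at its CH2 group (C3–C4) and the resulting alkoxide displaces the fluoride (O1–C8a). It exploits the 1,3-relationship of O1 and C3 and the ortho placement of C4 and O1 on ring A. Desulfurization, C6 formylation, Claisen–Schmidt condensation, a rhodium-catalysed asymmetric arylation for the diarylmethine centre and hydrogenolysis finish the synthesis.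

Key step: step 6

Remark: the target is read as (S) at C2 of the chroman and (R) at the diarylmethine carbon; chroman numbering (O1, C2, C3, C4, C4a, C5 to C8, C8a) is used for the pyran ring and ring A.

**Step 1**
Reactants: 1 2-fluoro-4-hydroxybenzaldehyde
Product: 2 4-(benzyloxy)-2-fluorobenzaldehyde
Conditions: BnBr, K2CO3, DMF, rt
Reagents that add atoms: benzyl bromide BrCc1ccccc1
Why: Williamson ether synthesis of the acidic para-formyl phenol; benzyl survives organolithium, base, hydride and formylation and is removed in the last step.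

**Step 2**
Reactants: 2 4-(benzyloxy)-2-fluorobenzaldehyde
Product: 3 2-[4-(benzyloxy)-2-fluorophenyl]-1,3-dithiane
Conditions: propane-1,3-dithiol, I2 (10 mol%), CH2Cl2, rt
Reagents that add atoms: propane-1,3-dithiol SCCCS
Why: Mild Lewis-acid-catalysed thioacetalization of the electron-rich aldehyde gives the dithiane that turns the future C4 into an acyl-anion equivalent (Corey–Seebach umpolung) without touching the aryl fluoride or the benzyl ether.

**Step 3**
Reactants: 4 5-hydroxy-2-methoxybenzaldehyde
Product: 5 5-(benzyloxy)-2-methoxybenzaldehyde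
Conditions: BnBr, K2CO3, DMF, rt
Reagents that add atoms: benzyl bromide BrCc1ccccc1
Why: Williamson ether synthesis of the only free phenol.

**Step 4**
Reactants: 5 5-(benzyloxy)-2-methoxybenzaldehyde
Product: 6 racemic 2-[5-(benzyloxy)-2-methoxyphenyl]oxirane
Conditions: Me3S+ I−, NaH, DMSO/THF, 0 °C → rt
Reagents that add atoms: trimethylsulfonium iodide C[S+](C)C.[I-]
Why: Corey–Chaykovsky epoxidation, in which dimethylsulfonium methylide adds to the aldehyde and the betaine closes to the terminal oxirane (racemic at this stage).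

**Step 5**
Reactants: 6 racemic 2-[5-(benzyloxy)-2-methoxyphenyl]oxirane
Product: 7 (R)-2-[5-(benzyloxy)-2-methoxyphenyl]oxirane
Conditions: (R,R)-(salen)Co(OAc) (trivalent cobalt; salen = N,N'-bis(3,5-di-tert-butylsalicylidene)cyclohexane-1,2-diamine; 0.5 mol%), H2O (0.55 equiv), THF, 0 °C → rt
Reagents that add atoms: none
Why: Hydrolytic kinetic resolution, in which the chiral cobalt salen complex should hydrolyse the (S)-oxirane much faster at its CH2 group and leave the (R)-oxirane, whose stereocentre becomes C2 of the chroman; the sense is the one known for terminal alkyl and aryl oxiranes with the (R,R)-catalyst.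

**Step 6**
Reactants: 3 2-[4-(benzyloxy)-2-fluorophenyl]-1,3-dithiane; 7 (R)-2-[5-(benzyloxy)-2-methoxyphenyl]oxirane
Product: 10 (2S)-7-(benzyloxy)-2-[5-(benzyloxy)-2-methoxyphenyl]spiro[chromane-4,2'-[1,3]dithiane], via 2-lithio-1,3-dithiane 8 (not isolated), via lithium alkoxide 9 (not isolated)
Conditions: n-BuLi, THF, −78 °C; then 7, DMPU, −78 → 0 °C; then KOtBu, 65 °C
Reagents that add atoms: none
Why: n-BuLi removes the acidic C2–H of the dithiane, and the Lewis-acid-free tertiary carbanion 8 opens oxirane 7 by SN2 at the unsubstituted CH2, which forms C3–C4 and leaves the stereocentre untouched. Exchange of lithium for potassium (KOtBu, DMPU) then lets alkoxide 9 attack the fluorine-bearing carbon ortho to the dithiane carbon in an intramolecular SNAr (Meisenheimer anion, loss of fluoride), which forms O1–C8a. The closest known reactions are the alkylation of 2-aryl-2-lithio-1,3-dithianes with terminal epoxides and the base-mediated cyclization of 3-(2-fluoroaryl)propan-1-ols to chromans. The pyran ring closes in a 6-exo-trig manner at the aromatic carbon; closure is helped by the geminal disubstitution at C4 (Thorpe–Ingold effect) and by the 7-benzyloxy group, which is meta to C8a and acts there mainly through its inductive pull. No new stereocentre is formed: C2 keeps the geometry of the (R)-oxirane and is (S) in the product only because the CIP ranking changes. The step needs terminal rather than benzylic opening of the oxirane, secured by the absence of a Lewis acid and the bulk of the carbanion, and deprotonation of the dithiane C–H rather than the arene C–H between F and OBn, secured by the much higher acidity of the former at −78 °C.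

**Step 7**
Reactants: 10 (2S)-7-(benzyloxy)-2-[5-(benzyloxy)-2-methoxyphenyl]spiro[chromane-4,2'-[1,3]dithiane]
Product: 11 (S)-7-(benzyloxy)-2-[5-(benzyloxy)-2-methoxyphenyl]chromane
Conditions: NiCl2·6H2O, NaBH4, MeOH/THF, 0 °C → rt
Reagents that add atoms: none
Why: Nickel boride desulfurization cleaves both benzylic C–S bonds and turns the dithioketal carbon into the C4 methylene; under these mild, non-acidic conditions the aryl benzyl ethers and the C2–O1 bond should persist and C2 is not touched.

**Step 8**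
Reactants: 11 (S)-7-(benzyloxy)-2-[5-(benzyloxy)-2-methoxyphenyl]chromane
Product: 13 (S)-7-(benzyloxy)-2-[5-(benzyloxy)-2-methoxyphenyl]chromane-6-carbaldehyde, via iminium chloride 12 (not isolated)
Conditions: POCl3, DMF, 0 → 60 °C; then aq NaOAc
Reagents that add atoms: N,N-dimethylformamide CN(C)C=O; water O
Why: Vilsmeier–Haack formylation at C6, which is para to O1 and ortho to the 7-benzyloxy group and less hindered than C8 between the two oxygens, while the hydroquinone-type ring on C2 is far less activated; hydrolysis of iminium 12 gives the aldehyde.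

**Step 9**
Reactants: 14 1-(4-hydroxy-2-methoxyphenyl)ethanone
Product: 15 1-[4-(benzyloxy)-2-methoxyphenyl]ethanone
Conditions: BnBr, K2CO3, DMF, rt
Reagents that add atoms: benzyl bromide BrCc1ccccc1
Why: Williamson ether synthesis; protection keeps the ketone enolizable and the later enone electrophilic, which a para phenoxide would not.

**Step 10**
Reactants: 13 (S)-7-(benzyloxy)-2-[5-(benzyloxy)-2-methoxyphenyl]chromane-6-carbaldehyde; 15 1-[4-(benzyloxy)-2-methoxyphenyl]ethanone
Product: 16 (E)-3-{(S)-7-(benzyloxy)-2-[5-(benzyloxy)-2-methoxyphenyl]chroman-6-yl}-1-[4-(benzyloxy)-2-methoxyphenyl]prop-2-en-1-one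
Conditions: KOH, EtOH/THF, rt
Reagents that add atoms: none
Why: Claisen–Schmidt condensation, in which the enolate of the methyl ketone adds to the non-enolizable aldehyde and E1cB dehydration gives the (E)-enone under thermodynamic control; C2 is not acidic and is unaffected.

**Step 11**
Reactants: 16 the (E)-enone of step 10; 17 [4-(benzyloxy)phenyl]boronic acid
Product: 18 (R)-3-{(S)-7-(benzyloxy)-2-[5-(benzyloxy)-2-methoxyphenyl]chroman-6-yl}-3-[4-(benzyloxy)phenyl]-1-[4-(benzyloxy)-2-methoxyphenyl]propan-1-one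
Conditions: [RhCl(C2H4)2]2 (2.5 mol%), (1S,4S)-2,5-diphenylbicyclo[2.2.2]octa-2,5-diene (5.5 mol%), KOH (0.5 equiv), dioxane/H2O, 50 °C
Reagents that add atoms: none
Why: Hayashi–Miyaura asymmetric 1,4-addition, in which transmetalation gives an aryl–rhodium species held by the chiral diene, the (E)-enone inserts through one enantioface and the rhodium enolate is protonated; the (S,S)-diene, which has the facial sense of (S)-BINAP with (E)-enones, should deliver the aryl group to the Si face of C-β (ranking ring A > C-α > H) and so set the (R) diarylmethine centre under catalyst control, independent of the remote C2 centre.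

**Step 12**
Reactants: 18 the ketone of step 11
Product: 19 (3R)-3-{(S)-7-(benzyloxy)-2-[5-(benzyloxy)-2-methoxyphenyl]chroman-6-yl}-3-[4-(benzyloxy)phenyl]-1-[4-(benzyloxy)-2-methoxyphenyl]propan-1-ol (both epimers at the carbinol carbon)
Conditions: NaBH4, MeOH/THF, 0 °C
Reagents that add atoms: none
Why: Hydride reduction of the aryl ketone; the new carbinol centre is formed without control, which does not matter because it is removed in step 13.

**Step 13**
Reactants: 19 the alcohol of step 12
Product: 20 (2S)-6-[(1R)-3-(4-hydroxy-2-methoxyphenyl)-1-(4-hydroxyphenyl)propyl]-2-(5-hydroxy-2-methoxyphenyl)chroman-7-ol (target)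
Conditions: H2 (1 atm), 10% Pd/C, EtOAc/MeOH, AcOH (cat.), rt
Reagents that add atoms: none
Why: Catalytic hydrogenolysis cleaves the four aryl benzyl ethers and the benzylic hydroxyl, which is activated by the para oxygen and ortho methoxy group of its ring, to CH2; under near-neutral conditions at 1 atm the cyclic benzylic C2–O1 ether and both stereocentres should persist.

**Compound list**

1 | 2-fluoro-4-hydroxybenzaldehyde | O=Cc1ccc(O)cc1F | starting material
2 | 4-(benzyloxy)-2-fluorobenzaldehyde | O=Cc1ccc(OCc2ccccc2)cc1F | intermediate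
3 | 2-[4-(benzyloxy)-2-fluorophenyl]-1,3-dithiane | Fc1cc(OCc2ccccc2)ccc1C1SCCCS1 | intermediate
4 | 5-hydroxy-2-methoxybenzaldehyde | COc1ccc(O)cc1C=O | starting material
5 | 5-(benzyloxy)-2-methoxybenzaldehyde | COc1ccc(OCc2ccccc2)cc1C=O | intermediate
6 | racemic 2-[5-(benzyloxy)-2-methoxyphenyl]oxirane | COc1ccc(OCc2ccccc2)cc1C1CO1 | intermediate
7 | (R)-2-[5-(benzyloxy)-2-methoxyphenyl]oxirane | COc1ccc(OCc2ccccc2)cc1[C@@H]1CO1 | intermediate
8 | 2-[4-(benzyloxy)-2-fluorophenyl]-2-lithio-1,3-dithiane | [Li]C1(c2ccc(OCc3ccccc3)cc2F)SCCCS1 | intermediate (not isolated)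
9 | lithium (S)-1-[5-(benzyloxy)-2-methoxyphenyl]-2-{2-[4-(benzyloxy)-2-fluorophenyl]-1,3-dithian-2-yl}ethan-1-olate | [Li]O[C@H](c1cc(OCc2ccccc2)ccc1OC)CC1(c2ccc(OCc3ccccc3)cc2F)SCCCS1 | intermediate (not isolated)
10 | (2S)-7-(benzyloxy)-2-[5-(benzyloxy)-2-methoxyphenyl]spiro[chromane-4,2'-[1,3]dithiane] | O1[C@H](c2cc(OCc3ccccc3)ccc2OC)CC2(SCCCS2)c2ccc(OCc3ccccc3)cc21 | intermediate
11 | (S)-7-(benzyloxy)-2-[5-(benzyloxy)-2-methoxyphenyl]chromane | O1[C@H](c2cc(OCc3ccccc3)ccc2OC)CCc2ccc(OCc3ccccc3)cc21 | intermediate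
12 | N-({(S)-7-(benzyloxy)-2-[5-(benzyloxy)-2-methoxyphenyl]chroman-6-yl}methylene)-N-methylmethanaminium chloride | O1[C@H](c2cc(OCc3ccccc3)ccc2OC)CCc2cc(C=[N+](C)C)c(OCc3ccccc3)cc21.[Cl-] | intermediate (not isolated)
13 | (S)-7-(benzyloxy)-2-[5-(benzyloxy)-2-methoxyphenyl]chromane-6-carbaldehyde | O1[C@H](c2cc(OCc3ccccc3)ccc2OC)CCc2cc(C=O)c(OCc3ccccc3)cc21 | intermediate
14 | 1-(4-hydroxy-2-methoxyphenyl)ethanone | CC(=O)c1ccc(O)cc1OC | starting material
15 | 1-[4-(benzyloxy)-2-methoxyphenyl]ethanone | CC(=O)c1ccc(OCc2ccccc2)cc1OC | intermediate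
16 | (E)-3-{(S)-7-(benzyloxy)-2-[5-(benzyloxy)-2-methoxyphenyl]chroman-6-yl}-1-[4-(benzyloxy)-2-methoxyphenyl]prop-2-en-1-one | O1[C@H](c2cc(OCc3ccccc3)ccc2OC)CCc2cc(/C=C/C(=O)c3ccc(OCc4ccccc4)cc3OC)c(OCc3ccccc3)cc21 | intermediate
17 | [4-(benzyloxy)phenyl]boronic acid | OB(O)c1ccc(OCc2ccccc2)cc1 | starting material
18 | (R)-3-{(S)-7-(benzyloxy)-2-[5-(benzyloxy)-2-methoxyphenyl]chroman-6-yl}-3-[4-(benzyloxy)phenyl]-1-[4-(benzyloxy)-2-methoxyphenyl]propan-1-one | COc1cc(OCc2ccccc2)ccc1C(=O)C[C@H](c1ccc(OCc2ccccc2)cc1)c1cc2c(cc1OCc1ccccc1)O[C@H](c1cc(OCc3ccccc3)ccc1OC)CC2 | intermediate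
19 | (3R)-3-{(S)-7-(benzyloxy)-2-[5-(benzyloxy)-2-methoxyphenyl]chroman-6-yl}-3-[4-(benzyloxy)phenyl]-1-[4-(benzyloxy)-2-methoxyphenyl]propan-1-ol (both carbinol epimers) | COc1cc(OCc2ccccc2)ccc1C(O)C[C@H](c1ccc(OCc2ccccc2)cc1)c1cc2c(cc1OCc1ccccc1)O[C@H](c1cc(OCc3ccccc3)ccc1OC)CC2 | intermediate
20 | (2S)-6-[(1R)-3-(4-hydroxy-2-methoxyphenyl)-1-(4-hydroxyphenyl)propyl]-2-(5-hydroxy-2-methoxyphenyl)chroman-7-ol | COc1cc(O)ccc1CC[C@H](c1ccc(O)cc1)c1cc2c(cc1O)O[C@H](c1cc(O)ccc1OC)CC2 | target

**Totals.** Total step count: 13. Longest linear sequence: 10 steps (steps 3, 4, 5, 6, 7, 8, 10, 11, 12, 13).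

**Steps most likely to fail**

1. Step 6. The alkoxide may fail to displace the unactivated fluoride before base-induced side reactions take over, or the carbanion may open the oxirane partly at the benzylic carbon. The fallback sets out from racemic oxirane 6 and comes back at 10; it closes the ring at O1–C2 by a Mitsunobu reaction instead of at O1–C8a. Resolution of 6 with the (S,S)-enantiomer of the cobalt catalyst leaves (S)-2-[5-(benzyloxy)-2-methoxyphenyl]oxirane F1. Commercial 4-(benzyloxy)-2-hydroxybenzaldehyde and propane-1,3-dithiol (I2 cat.) give 5-(benzyloxy)-2-(1,3-dithian-2-yl)phenol F2. Its dianion (n-BuLi, 2.1 equiv, THF, −78 → −20 °C) opens F1 at CH2 to give (R)-5-(benzyloxy)-2-{2-[2-(5-(benzyloxy)-2-methoxyphenyl)-2-hydroxyethyl]-1,3-dithian-2-yl}phenol F3. Mitsunobu cyclization (PPh3, DIAD, THF, 0 °C) lets the phenol oxygen displace the activated carbinol oxygen with inversion and should give 10 with (S) configuration.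

2. Step 11. Insertion of the hindered, electron-rich β-aryl enone may be slow, so that protodeboronation competes, or the facial selectivity may be insufficient. The fallback sets out from 11 and 15 and comes back at 18; it forms the bond from C6 of ring A to the methine carbon instead of the bond from the 4-oxygenated phenyl ring. Bromination of 11 (NBS, MeCN, 0 °C) gives (S)-7-(benzyloxy)-2-[5-(benzyloxy)-2-methoxyphenyl]-6-bromochromane F4. Miyaura borylation (Pd(dppf)Cl2, bis(pinacolato)diboron, KOAc, dioxane, 90 °C) gives the 6-(pinacolatoboryl)chromane F5. Claisen–Schmidt condensation of 15 with commercial 4-(benzyloxy)benzaldehyde (KOH, EtOH) gives the unhindered (E)-3-[4-(benzyloxy)phenyl]-1-[4-(benzyloxy)-2-methoxyphenyl]prop-2-en-1-one F6. Rhodium-catalysed addition of F5 to F6 with the antipodal (1R,4R)-diene should give 18; the ligand is inverted because the resident and incoming aryl groups are exchanged.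

3. Step 13. The longer exposure needed to remove the benzylic hydroxyl may lead to hydrogenolytic opening of the pyran ring at C2–O1, or deoxygenation may stay incomplete. The fallback sets out from 19 and comes back at 20; it takes the deoxygenation out of the hydrogenation. Ionic reduction of 19 (Et3SiH, TFA, CH2Cl2, −40 °C), in which the doubly activated benzylic cation is trapped by hydride, gives the tetrabenzyl ether (2S)-7-(benzyloxy)-2-[5-(benzyloxy)-2-methoxyphenyl]-6-{(1R)-1-[4-(benzyloxy)phenyl]-3-[4-(benzyloxy)-2-methoxyphenyl]propyl}chromane F7. A short transfer hydrogenolysis (10% Pd/C, cyclohexa-1,4-diene, EtOH/EtOAc, rt) then removes only the O-benzyl groups and gives 20.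

**Further compounds**

F1 | step 6 | (S)-2-[5-(benzyloxy)-2-methoxyphenyl]oxirane | COc1ccc(OCc2ccccc2)cc1[C@H]1CO1
F2 | step 6 | 5-(benzyloxy)-2-(1,3-dithian-2-yl)phenol | Oc1cc(OCc2ccccc2)ccc1C1SCCCS1
F3 | step 6 | (R)-5-(benzyloxy)-2-{2-[2-(5-(benzyloxy)-2-methoxyphenyl)-2-hydroxyethyl]-1,3-dithian-2-yl}phenol | O[C@@H](c1cc(OCc2ccccc2)ccc1OC)CC1(c2ccc(OCc3ccccc3)cc2O)SCCCS1
F4 | step 11 | (S)-7-(benzyloxy)-2-[5-(benzyloxy)-2-methoxyphenyl]-6-bromochromane | O1[C@H](c2cc(OCc3ccccc3)ccc2OC)CCc2cc(Br)c(OCc3ccccc3)cc21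
F5 | step 11 | (S)-7-(benzyloxy)-2-[5-(benzyloxy)-2-methoxyphenyl]-6-(4,4,5,5-tetramethyl-1,3,2-dioxaborolan-2-yl)chromane | O1[C@H](c2cc(OCc3ccccc3)ccc2OC)CCc2cc(B3OC(C)(C)C(C)(C)O3)c(OCc3ccccc3)cc21
F6 | step 11 | (E)-3-[4-(benzyloxy)phenyl]-1-[4-(benzyloxy)-2-methoxyphenyl]prop-2-en-1-one | COc1cc(OCc2ccccc2)ccc1C(=O)/C=C/c1ccc(OCc2ccccc2)cc1
F7 | step 13 | (2S)-7-(benzyloxy)-2-[5-(benzyloxy)-2-methoxyphenyl]-6-{(1R)-1-[4-(benzyloxy)phenyl]-3-[4-(benzyloxy)-2-methoxyphenyl]propyl}chromane | COc1cc(OCc2ccccc2)ccc1CC[C@H](c1ccc(OCc2ccccc2)cc1)c1cc2c(cc1OCc1ccccc1)O[C@H](c1cc(OCc3ccccc3)ccc1OC)CC2
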